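**Retrosynthetic overview**

1. Target 23 ⇐ lactol 21 (dehydration) ⇐ 15,16-olide 19 ⇐ triol 17: the dihydrofuran ring is closed last; the tetrahydrofuran ring (C9–O–C13) is closed before it by 5-exo opening of a reagent-set C13 epoxide by the C9 hydroxyl.
2. C12–C16 come from 3-methylbut-3-en-1-ol, joined to C11 by opening the 9α,11-spiro-epoxide 12 with its dianion; 12 ⇐ LiAlH4 reduction of the 11,6β-lactone 9.
3. C5–C6 and C9–C10 (ring B) ⇐ [4+2] of 3-hydroxy-4-methyl-2-pyrone 4 (its C6–C5–C4–C3 become C6–C7–C8–C9, O1 stays on C6, the lactone carbonyl becomes C11) with the C5=C10 bond of enone 5; C5, C6, C9 and C10 are set here, C8 by hydrogenation of the adduct.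
4. Enabling feature: ring B carries the oxygen on C6 and carbon C11 on C9 in a 1,4 relation on the same face as H-5 and CH3-20 (cis A/B fusion), and C9 is a tertiary carbinol. This is the pattern of an endo 3-hydroxy-2-pyrone cycloadduct, whose lactone bridge C6–O–C11(=O)–C9 serves as a temporary ring; the C1 carbonyl of 5 is a temporary activating group (removed in step 5).
5. Ring order: A (purchased) → B (step 3) → tetrahydrofuran (step 9) → dihydrofuran (steps 10–13).

Key step: step 3

Remark: 1, 5 and 13 are taken as purchasable; positions are numbered as in labdane (C17 on C8, C18/C19 on C4, C20 on C10), β is the face of ring B that carries C20, and the target SMILES is read as the 5β-H (A/B cis) compound (5R,6R,8R,9R,10S,13R).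

**Route**

Step 1
Reactants: 1 4-methyl-5,6-dihydro-2H-pyran-2-one
Product: 2 rac-3-hydroxy-4-methyl-3,6-dihydro-2H-pyran-2-one
Conditions: KN(SiMe3)2 (1.05 equiv), THF, −78 °C; 2-(phenylsulfonyl)-3-phenyloxaziridine, −78 °C; AcOH quench at −78 °C
Reagents that add atoms: 2-(phenylsulfonyl)-3-phenyloxaziridine, O=S(=O)(c1ccccc1)N1OC1c1ccccc1
Why: γ-Deprotonation gives the potassium dienolate, which is oxidised at the α-carbon by the N-sulfonyloxaziridine (enolate α-hydroxylation); the new stereocentre forms as a racemate and is erased in step 2.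

Step 2
Reactants: 2 rac-3-hydroxy-4-methyl-3,6-dihydro-2H-pyran-2-one
Product: 4 3-hydroxy-4-methyl-2H-pyran-2-one, via pyrandione 3 (not isolated)
Conditions: Dess–Martin periodinane, CH2Cl2, 0 °C → rt; then Et3N (0.2 equiv), rt
Reagents that add atoms: none
Why: Dess–Martin oxidation of the secondary allylic alcohol gives the 2,3-dione 3, and amine-mediated enolisation through the vinylogous C6 methylene should deliver the conjugated 3-hydroxy-2-pyrone (keto–enol tautomerisation); no stereocentre remains.

Step 3
Reactants: 4 3-hydroxy-4-methyl-2H-pyran-2-one, 5 2,4,4-trimethylcyclohex-2-en-1-one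
Product: 6 9α-hydroxy-1-oxo-12,13,14,15,16-pentanor-5β-labd-7-en-11,6β-olide (endo adduct; H-5 and CH3-20 cis, both on the face of the lactone bridge)
Conditions: 1-[3,5-bis(trifluoromethyl)phenyl]-3-[(8S,9S)-6'-methoxycinchonan-9-yl]thiourea (10 mol %), CH2Cl2, 10 kbar, 25 °C
Reagents that add atoms: none
Why: Proposed new method: the quinuclidine nitrogen deprotonates 4 to a chiral ammonium 3-oxidopyrone ion pair while the thiourea hydrogen-bonds the carbonyl of 5, and under 10 kbar (bond formation to a neopentyl and a fully substituted carbon has a strongly negative activation volume) the nucleophilic vinylogous terminus C6 of the pyrone should add to the enone β-carbon (C5–C6) and the resulting enolate carbon to the pyrone C3 carbonyl (C9–C10), as an asynchronous [4+2] cycloaddition or, in the stepwise limit, a vinylogous Michael addition followed by aldol closure. The closest known reaction type is the tertiary-amine- and cinchona-thiourea-catalysed Diels–Alder reaction of 3-hydroxy-2-pyrones with electron-poor alkenes, simple enones included; an α-methyl cyclohexenone with a quaternary γ-carbon has not been shown in it. The step closes ring B as the cyclohexene of a 2-oxabicyclo[2.2.2]octenone by a suprafacial [4π+2π] mode (6-(enolexo)-exo-trig for the second bond if stepwise). C5 and C10 (H-5 and CH3-20 cis) follow from suprafacial addition across the ring-A alkene, C6 and C9 are the bridgeheads tied cis by the lactone bridge, their relation to C5/C10 comes from the endo placement of the ring-A carbonyl under C7=C8, and the absolute sense comes from the catalyst-shielded face of the ion pair (quinine-derived catalyst proposed; its quinidine-derived pseudo-enantiomer gives the antipode). The step needs regio-, endo- and facial selectivity: polarity matching of pyrone C6 with the enone β-carbon secures the first, secondary orbital overlap together with the thiourea–carbonyl hydrogen bond the second, the chiral ion pair the third.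

Step 4
Reactants: 6 9α-hydroxy-1-oxo-12,13,14,15,16-pentanor-5β-labd-7-en-11,6β-olide
Product: 7 9α-hydroxy-1-oxo-12,13,14,15,16-pentanor-5β,8βH-labdan-11,6β-olide (CH3-17 α)
Conditions: H2 (1 atm), Pd/C, EtOAc, rt
Reagents that add atoms: none
Why: In this catalytic hydrogenation the face of the C7=C8 bridge that looks towards C1 and C4 of the endo ring A is blocked, so hydrogen should add from the side of the flat lactone bridge and set C8 with H-8β and CH3-17α.

Step 5
Reactants: 7 9α-hydroxy-1-oxo-12,13,14,15,16-pentanor-5β,8βH-labdan-11,6β-olide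
Product: 9 9α-hydroxy-12,13,14,15,16-pentanor-5β,8βH-labdan-11,6β-olide, via tosylhydrazone 8 (not isolated)
Conditions: TsNHNH2, PPTS (cat.), EtOH, 60 °C; concentrate; catecholborane, CHCl3, 0 °C → rt; NaOAc·3H2O, 60 °C
Reagents that add atoms: none
Why: Condensation to the tosylhydrazone and hydride delivery from catecholborane, followed by acetate-induced loss of sulfinate and N2 (tosylhydrazone reduction, a mild Wolff–Kishner-type deoxygenation), should remove the activating carbonyl without touching the lactone, the tertiary alcohol or any stereocentre.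

Step 6
Reactants: 9 9α-hydroxy-12,13,14,15,16-pentanor-5β,8βH-labdan-11,6β-olide
Product: 10 12,13,14,15,16-pentanor-5β,8βH-labdane-6β,9α,11-triol
Conditions: LiAlH4, THF, 0 °C → reflux
Reagents that add atoms: none
Why: LiAlH4 reduction of the lactone opens the temporary bridge to the C11 primary and C6β secondary alcohols, with C6 and C9 untouched.

Step 7
Reactants: 10 12,13,14,15,16-pentanor-5β,8βH-labdane-6β,9α,11-triol
Product: 12 9α,11-epoxy-12,13,14,15,16-pentanor-5β,8βH-labdan-6β-ol, via tosylate 11 (not isolated)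
Conditions: TsCl (1.1 equiv), pyridine, CH2Cl2, 0 °C; then K2CO3, MeOH, rt
Reagents that add atoms: none
Why: The primary hydroxyl should be sulfonylated selectively and the adjacent tertiary alkoxide then displaces the tosylate in a 3-exo-tet closure (intramolecular Williamson etherification), which is much faster than bridging from the C6 hydroxyl and leaves the C9–O bond and its configuration intact.

Step 8
Reactants: 12 9α,11-epoxy-12,13,14,15,16-pentanor-5β,8βH-labdan-6β-ol, 13 3-methylbut-3-en-1-ol
Product: 15 5β,8βH-labd-13(16)-ene-6β,9α,15-triol, via dianion 14 (not isolated)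
Conditions: 13, n-BuLi (2 equiv), TMEDA, Et2O/hexane, 0 °C → rt; then 12, THF, −40 → 0 °C; H2O quench
Reagents that add atoms: none
Why: The 2-substituted allyllithium terminus of the dianion should open the spiro-epoxide at its CH2 carbon (SN2 epoxide opening by an allyl anion), forming C11–C12 at low temperature before the C6 alkoxide can attack, and returning the C9 hydroxyl with its configuration.

Step 9
Reactants: 15 5β,8βH-labd-13(16)-ene-6β,9α,15-triol
Product: 17 (13R)-9α,13-epoxy-5β,8βH-labdane-6β,15,16-triol, via epoxide 16 (not isolated)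
Conditions: Hf(OtBu)4 (10 mol %), enantiopure trans-N,N'-(cyclohexane-1,2-diyl)bis(N-hydroxy-2,2-diphenylacetamide) (12 mol %), cumene hydroperoxide, toluene, 0 °C; then camphorsulfonic acid (10 mol %), CH2Cl2, 0 °C
Reagents that add atoms: cumene hydroperoxide, CC(C)(OO)c1ccccc1
Why: The primary homoallylic hydroxyl binds the chiral hafnium bishydroxamate, which transfers oxygen to one face of the 1,1-disubstituted alkene (hydroxyl-directed catalytic asymmetric epoxidation, ligand antipode selected for the 13S epoxide), and acid then lets the C9 hydroxyl open the epoxide at its tertiary carbon in a 5-exo-tet attack with inversion, which closes the tetrahydrofuran and sets C13 as R.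

Step 10
Reactants: 17 (13R)-9α,13-epoxy-5β,8βH-labdane-6β,15,16-triol
Product: 19 (13R)-6β-hydroxy-9α,13-epoxy-5β,8βH-labdan-15,16-olide, via lactol 18 (not isolated)
Conditions: TEMPO (20 mol %), PhI(OAc)2 (2.5 equiv), CH2Cl2, rt
Reagents that add atoms: none
Why: The oxoammonium species (TEMPO-catalysed alcohol oxidation) should oxidise the less hindered C15 primary alcohol first, the aldehyde is trapped by the neopentyl C16 hydroxyl as lactol 18 and this is oxidised on to the γ-lactone, while the hindered secondary C6 hydroxyl is left.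

Step 11
Reactants: 19 (13R)-6β-hydroxy-9α,13-epoxy-5β,8βH-labdan-15,16-olide
Product: 20 (13R)-6β-acetoxy-9α,13-epoxy-5β,8βH-labdan-15,16-olide
Conditions: Ac2O, DMAP (cat.), pyridine, rt
Reagents that add atoms: acetic anhydride, CC(=O)OC(C)=O
Why: DMAP-catalysed acylation (esterification) acetylates the only hydroxyl left, the secondary C6β alcohol, with retention.

Step 12
Reactants: 20 (13R)-6β-acetoxy-9α,13-epoxy-5β,8βH-labdan-15,16-olide
Product: 21 (13R)-6β-acetoxy-9α,13;15,16-diepoxy-5β,8βH-labdan-15-ol (anomer mixture)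
Conditions: disiamylborane (from BH3·SMe2 and 2-methylbut-2-ene), THF, 0 °C → rt; MeOH, aq. NaHCO3
Reagents that add atoms: none
Why: Disiamylborane reduces γ-lactones to lactols but does not reduce ordinary esters (chemoselective dialkylborane reduction), so the acetate should survive; the lactol carbon forms as an anomer mixture that is removed in step 13.

Step 13
Reactants: 21 (13R)-6β-acetoxy-9α,13;15,16-diepoxy-5β,8βH-labdan-15-ol
Product: 23 (5R,6R,8R,9R,10S,13R)-6-acetoxy-9,13;15,16-diepoxylabd-14-ene (CNP0242014.2), via mesylate 22 (not isolated)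
Conditions: MsCl, Et3N (excess), CH2Cl2, −20 °C → reflux; chromatography on Et3N-deactivated silica
Reagents that add atoms: none
Why: Sulfonylation of the lactol hydroxyl and amine-induced elimination (dehydration of a lactol to a cyclic enol ether) can place the double bond only at C14=C15 because C13 is quaternary, and the basic medium protects the acid-labile spiro enol ether.

**Compound list**

1 | 4-methyl-5,6-dihydro-2H-pyran-2-one | CC1=CC(=O)OCC1 | starting material
2 | rac-3-hydroxy-4-methyl-3,6-dihydro-2H-pyran-2-one | CC1=CCOC(=O)C1O | intermediate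
3 | 4-methyl-6H-pyran-2,3-dione | CC1=CCOC(=O)C1=O | intermediate (not isolated)
4 | 3-hydroxy-4-methyl-2H-pyran-2-one | CC1=C(O)C(=O)OC=C1 | intermediate
5 | 2,4,4-trimethylcyclohex-2-en-1-one | CC1=CC(C)(C)CCC1=O | starting material
6 | 9α-hydroxy-1-oxo-12,13,14,15,16-pentanor-5β-labd-7-en-11,6β-olide | O=C3O[C@@H]1C=C(C)[C@@]3(O)[C@@]2(C)C(=O)CCC(C)(C)[C@@H]12 | intermediate
7 | 9α-hydroxy-1-oxo-12,13,14,15,16-pentanor-5β,8βH-labdan-11,6β-olide | O=C3O[C@@H]1C[C@@H](C)[C@@]3(O)[C@@]2(C)C(=O)CCC(C)(C)[C@@H]12 | intermediate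
8 | 1-(p-toluenesulfonyl)hydrazone of 7 | O=C3O[C@@H]1C[C@@H](C)[C@@]3(O)[C@@]2(C)C(=NNS(=O)(=O)c4ccc(C)cc4)CCC(C)(C)[C@@H]12 | intermediate (not isolated)
9 | 9α-hydroxy-12,13,14,15,16-pentanor-5β,8βH-labdan-11,6β-olide | O=C3O[C@@H]1C[C@@H](C)[C@@]3(O)[C@@]2(C)CCCC(C)(C)[C@@H]12 | intermediate
10 | 12,13,14,15,16-pentanor-5β,8βH-labdane-6β,9α,11-triol | O[C@@H]1C[C@@H](C)[C@@](CO)(O)[C@@]2(C)CCCC(C)(C)[C@@H]12 | intermediate
11 | 11-O-(p-toluenesulfonyl) derivative of 10 | O[C@@H]1C[C@@H](C)[C@@](COS(=O)(=O)c3ccc(C)cc3)(O)[C@@]2(C)CCCC(C)(C)[C@@H]12 | intermediate (not isolated)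
12 | 9α,11-epoxy-12,13,14,15,16-pentanor-5β,8βH-labdan-6β-ol | O[C@@H]1C[C@@H](C)[C@]3(CO3)[C@@]2(C)CCCC(C)(C)[C@@H]12 | intermediate
13 | 3-methylbut-3-en-1-ol | CC(=C)CCO | starting material
14 | dilithium dianion of 13 (2-substituted allyllithium alkoxide) | [Li+].[Li+].[CH2-]C(=C)CC[O-] | intermediate (not isolated)
15 | 5β,8βH-labd-13(16)-ene-6β,9α,15-triol | O[C@@H]1C[C@@H](C)[C@](O)(CCC(=C)CCO)[C@@]2(C)CCCC(C)(C)[C@@H]12 | intermediate
16 | (13S)-13,16-epoxy-5β,8βH-labdane-6β,9α,15-triol | O[C@@H]1C[C@@H](C)[C@](O)(CC[C@]3(CCO)CO3)[C@@]2(C)CCCC(C)(C)[C@@H]12 | intermediate (not isolated)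
17 | (13R)-9α,13-epoxy-5β,8βH-labdane-6β,15,16-triol | O[C@@H]1C[C@@H](C)[C@]2(CC[C@](CO)(CCO)O2)[C@@]2(C)CCCC(C)(C)[C@@H]12 | intermediate
18 | (13R)-9α,13;15,16-diepoxy-5β,8βH-labdane-6β,15-diol | O[C@@H]1C[C@@H](C)[C@]2(CC[C@]3(CC(O)OC3)O2)[C@@]2(C)CCCC(C)(C)[C@@H]12 | intermediate (not isolated)
19 | (13R)-6β-hydroxy-9α,13-epoxy-5β,8βH-labdan-15,16-olide | O[C@@H]1C[C@@H](C)[C@]2(CC[C@]3(CC(=O)OC3)O2)[C@@]2(C)CCCC(C)(C)[C@@H]12 | intermediate
20 | (13R)-6β-acetoxy-9α,13-epoxy-5β,8βH-labdan-15,16-olide | CC(=O)O[C@@H]1C[C@@H](C)[C@]2(CC[C@]3(CC(=O)OC3)O2)[C@@]2(C)CCCC(C)(C)[C@@H]12 | intermediate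
21 | (13R)-6β-acetoxy-9α,13;15,16-diepoxy-5β,8βH-labdan-15-ol | CC(=O)O[C@@H]1C[C@@H](C)[C@]2(CC[C@]3(CC(O)OC3)O2)[C@@]2(C)CCCC(C)(C)[C@@H]12 | intermediate
22 | 15-O-methanesulfonyl derivative of 21 | CC(=O)O[C@@H]1C[C@@H](C)[C@]2(CC[C@]3(CC(OS(C)(=O)=O)OC3)O2)[C@@]2(C)CCCC(C)(C)[C@@H]12 | intermediate (not isolated)
23 | (5R,6R,8R,9R,10S,13R)-6-acetoxy-9,13;15,16-diepoxylabd-14-ene (CNP0242014.2) | CC(=O)O[C@@H]1C[C@@H](C)[C@]2(CC[C@]3(C=COC3)O2)[C@@]2(C)CCCC(C)(C)[C@@H]12 | target

**Step count**

Total steps: 13. Longest linear sequence: 13 steps (1 → 23); 5 and 13 enter as purchased partners in steps 3 and 8.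

**Steps most likely to fail**

Step 3 (proposed new method). Bond formation at the neopentyl β-carbon and the fully substituted α-carbon of 5 may be too slow for the ion-pair catalyst to control. Conversion could then stall, the adduct could revert by retro-aldol opening, or the endo and facial selectivity could erode. The fallback uses known chemistry, sets out from 4 and 5 and comes back at 6. The cycloaddition is run without asymmetric induction under the established amine-base conditions for 3-hydroxy-2-pyrones (Et3N, CH2Cl2) at 12–15 kbar, the usual remedy for hindered pyrone cycloadditions. This gives 6 as a racemate together with its enantiomer ent-6 F1. The enantiomers are separated by preparative chromatography on a chiral stationary phase, so that the absolute configuration comes from a resolution and not from the catalyst.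

Step 9. Oxygen transfer may show poor facial selectivity (competing direction by the tertiary C9 hydroxyl, mismatch with the chiral substrate), or the acid-mediated opening may drift towards an SN1 course; either leads to C13 epimers. The fallback sets out from 15 and comes back at 19. 15 is epoxidised without a chiral ligand (VO(acac)2, t-BuOOH, then camphorsulfonic acid) and the mixture is taken through step 10. This passes through (13R)-13,16-epoxy-5β,8βH-labdane-6β,9α,15-triol F2, (13S)-9α,13-epoxy-5β,8βH-labdane-6β,15,16-triol F3 and (13S)-9α,13;15,16-diepoxy-5β,8βH-labdane-6β,15-diol F4 alongside 16–18, and ends in 19 together with its C13 epimer, (13S)-6β-hydroxy-9α,13-epoxy-5β,8βH-labdan-15,16-olide F5. F5 is separated and treated with DBU in THF. Retro-oxa-Michael opening to 6β,9α-dihydroxy-5β,8βH-labd-13-en-15,16-olide F6 and re-closure re-establish the 19/F5 mixture, which is separated again. C13 is thus corrected by equilibration and recycling at the β-alkoxy lactone stage instead of by kinetic reagent control.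

Step 8. SN2 attack at the neopentyl-type epoxide carbon may be outrun by attack of the C6 alkoxide on C11 (6-exo closure to a 6β,11-ether) or by base-induced isomerisation of the epoxide. The fallback sets out from 12 and comes back at 15. LiI in THF opens 12 to 11-iodo-12,13,14,15,16-pentanor-5β,8βH-labdane-6β,9α-diol F7. Keck radical allylation of F7 with 3-[(tributylstannyl)methyl]but-3-en-1-ol F8 (made from dianion 14 and Bu3SnCl), AIBN, benzene, 80 °C, forms C11–C12 through the primary C11 radical. This radical is insensitive to the neopentyl environment and to free hydroxyls, and the reaction gives 15 directly.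

**Further compounds**

F1 | step 3 | ent-6, (enantiomer of 6) 9-hydroxy-1-oxo-pentanorlabd-7-en-11,6-olide with all four stereocentres inverted | O=C3O[C@H]1C=C(C)[C@]3(O)[C@]2(C)C(=O)CCC(C)(C)[C@H]12
F2 | step 9 | (13R)-13,16-epoxy-5β,8βH-labdane-6β,9α,15-triol | O[C@@H]1C[C@@H](C)[C@](O)(CC[C@@]3(CCO)CO3)[C@@]2(C)CCCC(C)(C)[C@@H]12
F3 | step 9 | (13S)-9α,13-epoxy-5β,8βH-labdane-6β,15,16-triol | O[C@@H]1C[C@@H](C)[C@]2(CC[C@@](CO)(CCO)O2)[C@@]2(C)CCCC(C)(C)[C@@H]12
F4 | step 9 | (13S)-9α,13;15,16-diepoxy-5β,8βH-labdane-6β,15-diol | O[C@@H]1C[C@@H](C)[C@]2(CC[C@@]3(CC(O)OC3)O2)[C@@]2(C)CCCC(C)(C)[C@@H]12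
F5 | step 9 | (13S)-6β-hydroxy-9α,13-epoxy-5β,8βH-labdan-15,16-olide | O[C@@H]1C[C@@H](C)[C@]2(CC[C@@]3(CC(=O)OC3)O2)[C@@]2(C)CCCC(C)(C)[C@@H]12
F6 | step 9 | 6β,9α-dihydroxy-5β,8βH-labd-13-en-15,16-olide | O[C@@H]1C[C@@H](C)[C@](O)(CCC3=CC(=O)OC3)[C@@]2(C)CCCC(C)(C)[C@@H]12
F7 | step 8 | 11-iodo-12,13,14,15,16-pentanor-5β,8βH-labdane-6β,9α-diol | O[C@@H]1C[C@@H](C)[C@@](CI)(O)[C@@]2(C)CCCC(C)(C)[C@@H]12
F8 | step 8 | 3-[(tributylstannyl)methyl]but-3-en-1-ol | CCCC[Sn](CCCC)(CCCC)CC(=C)CCO
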